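**Retrosynthetic overview** (chroman atoms O1, C2, C3, C4, C4a, C5–C8, C8a; quinone ring B atoms primed, C1′–C6′, with C5′ bonded to C3)
1. Target 25 ⇐ silyl ether 24 ⇐ thermal ring expansion of 4-alkynyl-4-hydroxycyclobutenone 23, which closes quinone ring B at the C4′–C5′ bond; 23 ⇐ dimethyl squarate 11 + (S)-3-ethynylchroman 21.
2. Enabling feature: ring B is C1′(=O)–C2′(OMe)=C3′(OMe)–C4′(=O), the C4O4 core of a squarate ester, closed by C5′(–C3)=C6′(H), a terminal alkyne. Ring A (C4a, C5–C8, C8a with O1, 8-OMe, 7-OMe, 6-OH) is the same unit at the hydroquinone level.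
3. Ring A therefore comes from a first squarate/alkyne ring expansion on the propargyl arm of a chiral 1-alkyne (quinone 14); the pyran ring follows by reduction and O1–C2 closure onto a tosylate.
4. The ethynyl group of 21 comes from a dimethyl acetal (masked aldehyde); C3 is set by Evans alkylation of a pent-4-ynoyl imide with trimethyl orthoformate.
5. Order of ring formation: carbocycle A (step 6), pyran ring (step 7), quinone ring B (step 12).

Key step: step 12

Remark: the carbinol carbons of cyclobutenones 13 and 23 form as epimer mixtures and are used as such, because both become quinone carbonyl carbons. Transient species inside a single thermal or carbene step (ketenes, diradicals, carbenes) are described in the Why lines and carry no number.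

**Route**

Step 1
Reactants: 1 pent-4-ynoic acid; 2 (R)-4-benzyl-1,3-oxazolidin-2-one
Product: 4 (R)-4-benzyl-3-(pent-4-ynoyl)-1,3-oxazolidin-2-one, via mixed anhydride 3 (not isolated)
Conditions: PivCl, Et3N, THF, −20 °C; then 2, LiCl, −20 °C → rt
Reagents that add atoms: (R)-4-benzyl-1,3-oxazolidin-2-one (2), O=C1N[C@H](Cc2ccccc2)CO1
Why: N-Acylation of the oxazolidinone through the pivaloyl mixed anhydride (LiCl-assisted) is a standard route to Evans imides and tolerates the terminal alkyne; no stereocentre is formed.

Step 2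
Reactants: 4 (R)-4-benzyl-3-(pent-4-ynoyl)-1,3-oxazolidin-2-one; 5 trimethyl orthoformate
Product: 7 (R)-4-benzyl-3-[(S)-2-(dimethoxymethyl)pent-4-ynoyl]-1,3-oxazolidin-2-one, via titanium enolate 6 (not isolated)
Conditions: TiCl4, i-Pr2NEt, CH2Cl2, 0 °C; then 5, 0 °C
Reagents that add atoms: trimethyl orthoformate (5), COC(OC)OC
Why: Evans alkylation of the chelated (Z)-titanium enolate with the dimethoxycarbenium electrophile released from the orthoformate, which enters on the face opposite the benzyl group of the (R)-auxiliary and thereby sets the (S)-configured α-carbon that becomes C3 of the chroman.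

Step 3
Reactants: 7 (R)-4-benzyl-3-[(S)-2-(dimethoxymethyl)pent-4-ynoyl]-1,3-oxazolidin-2-one
Product: 8 (R)-2-(dimethoxymethyl)pent-4-yn-1-ol
Conditions: LiBH4, MeOH (1 equiv), THF, 0 °C
Reagents that add atoms: none
Why: Reductive removal of the oxazolidinone auxiliary with LiBH4 should give the primary alcohol, leave acetal and alkyne untouched, and remove the α-carbonyl that could otherwise epimerise the new stereocentre.

Step 4
Reactants: 8 (R)-2-(dimethoxymethyl)pent-4-yn-1-ol; 9 4-methylbenzenesulfonyl chloride
Product: 10 (R)-2-(dimethoxymethyl)pent-4-yn-1-yl 4-methylbenzenesulfonate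
Conditions: TsCl, Et3N, DMAP (cat.), CH2Cl2, 0 °C → rt
Reagents that add atoms: 4-methylbenzenesulfonyl chloride (9), Cc1ccc(cc1)S(Cl)(=O)=O
Why: Sulfonylation of the primary alcohol installs the leaving group for the later O1–C2 closure without touching the stereocentre.

Step 5
Reactants: 10 (R)-2-(dimethoxymethyl)pent-4-yn-1-yl 4-methylbenzenesulfonate; 11 dimethyl squarate
Product: 13 (R)-2-(dimethoxymethyl)-5-(1-hydroxy-2,3-dimethoxy-4-oxocyclobut-2-en-1-yl)pent-4-yn-1-yl 4-methylbenzenesulfonate, via lithium acetylide 12 (not isolated)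
Conditions: n-BuLi (1.0 equiv), THF, −78 °C; then 11, −78 °C; aq NH4Cl
Reagents that add atoms: dimethyl squarate (11), COC1=C(OC)C(=O)C1=O
Why: Deprotonation of the terminal alkyne (much faster at −78 °C than attack of n-BuLi on the primary tosylate) and 1,2-addition of the lithium acetylide to one of the two equivalent ketone carbonyls of the squarate ester; the new carbinol carbon forms as an inconsequential epimer mixture.

Step 6
Reactants: 13 (R)-2-(dimethoxymethyl)-5-(1-hydroxy-2,3-dimethoxy-4-oxocyclobut-2-en-1-yl)pent-4-yn-1-yl 4-methylbenzenesulfonate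
Product: 14 (R)-3-(4,5-dimethoxy-3,6-dioxocyclohexa-1,4-dien-1-yl)-2-(dimethoxymethyl)propyl 4-methylbenzenesulfonate
Conditions: p-xylene (0.02 M), 138 °C, Ar
Reagents that add atoms: none
Why: Moore rearrangement (4π-electrocyclic opening to the enynylketene, six-membered closure to a diradical, hydrogen transfer) should convert the strained adduct into the 2,3-dimethoxy-5-alkyl-1,4-benzoquinone that already carries all four oxygen atoms of ring A, the primary-alkyl alkyne substituent favouring quinone over cyclopentenedione formation.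

Step 7
Reactants: 14 (R)-3-(4,5-dimethoxy-3,6-dioxocyclohexa-1,4-dien-1-yl)-2-(dimethoxymethyl)propyl 4-methylbenzenesulfonate
Product: 16 (R)-3-(dimethoxymethyl)-7,8-dimethoxychroman-6-ol, via hydroquinone 15 (not isolated)
Conditions: H2 (1 atm), 10% Pd/C, EtOAc, rt; filter under Ar; then K2CO3, DMF (0.02 M), 50 °C
Reagents that add atoms: none
Why: Hydrogenation reduces the quinone to the hydroquinone, and of its two phenoxides only the one ortho to the side chain can displace the primary tosylate (intramolecular Williamson etherification, 6-exo-tet), which closes the pyran ring and leaves the para hydroxyl as the free 6-OH with C3 untouched.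

Step 8
Reactants: 16 (R)-3-(dimethoxymethyl)-7,8-dimethoxychroman-6-ol; 17 chlorotriisopropylsilane
Product: 18 (R)-3-(dimethoxymethyl)-7,8-dimethoxy-6-(triisopropylsilyloxy)chroman
Conditions: TIPSCl, imidazole, DMF, rt
Reagents that add atoms: chlorotriisopropylsilane (17), CC(C)[Si](Cl)(C(C)C)C(C)C
Why: Silylation of the only free hydroxyl; the aryl TIPS ether shields the electron-rich, hydrogen-donating phenol and should tolerate the mild acid, methanolic carbonate, n-BuLi and heat that follow.

Step 9
Reactants: 18 (R)-3-(dimethoxymethyl)-7,8-dimethoxy-6-(triisopropylsilyloxy)chroman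
Product: 19 (R)-7,8-dimethoxy-6-(triisopropylsilyloxy)chroman-3-carbaldehyde
Conditions: p-TsOH·H2O (cat.), acetone/H2O (10:1), rt; used crude
Reagents that add atoms: water, O
Why: Acid-catalysed acetal hydrolysis (transacetalisation to acetone) under mild conditions unmasks the aldehyde, which is used crude to limit enolisation at C3.

Step 10
Reactants: 19 (R)-7,8-dimethoxy-6-(triisopropylsilyloxy)chroman-3-carbaldehyde; 20 dimethyl (1-diazo-2-oxopropyl)phosphonate
Product: 21 (S)-3-ethynyl-7,8-dimethoxy-6-(triisopropylsilyloxy)chroman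
Conditions: 20, K2CO3, MeOH, 0 °C → rt
Reagents that add atoms: dimethyl (1-diazo-2-oxopropyl)phosphonate (20), COP(=O)(OC)C(=[N+]=[N-])C(C)=O
Why: Ohira–Bestmann variant of the Seyferth–Gilbert homologation (alkylidene carbene, 1,2-hydrogen shift) turns the aldehyde into the terminal alkyne under mild carbonate conditions that α-branched β-alkoxy aldehydes normally survive without loss of configuration.

Step 11
Reactants: 21 (S)-3-ethynyl-7,8-dimethoxy-6-(triisopropylsilyloxy)chroman; 11 dimethyl squarate
Product: 23 4-{[(S)-7,8-dimethoxy-6-(triisopropylsilyloxy)chroman-3-yl]ethynyl}-4-hydroxy-2,3-dimethoxycyclobut-2-en-1-one, via lithium acetylide 22 (not isolated)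
Conditions: n-BuLi (1.0 equiv), THF, −78 °C; then 11, −78 °C; aq NH4Cl
Reagents that add atoms: dimethyl squarate (11), COC1=C(OC)C(=O)C1=O
Why: 1,2-Addition of the lithium acetylide to dimethyl squarate as in step 5; the aryl silyl ether is inert to n-BuLi at −78 °C and the carbinol epimers are again inconsequential.

Step 12
Reactants: 23 4-{[(S)-7,8-dimethoxy-6-(triisopropylsilyloxy)chroman-3-yl]ethynyl}-4-hydroxy-2,3-dimethoxycyclobut-2-en-1-one
Product: 24 5-[(S)-7,8-dimethoxy-6-(triisopropylsilyloxy)chroman-3-yl]-2,3-dimethoxy-1,4-benzoquinone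
Conditions: p-xylene (0.01 M, degassed), 138 °C, Ar
Reagents that add atoms: none
Why: Heating opens the strained cyclobutenone by 4π-electrocyclic cleavage of its C1–C4 bond (hydroxyl rotating outward, so the alkynyl group lies cis to the ketene), and the ketene carbon of the resulting (2-alkynylethenyl)ketene then bonds to the distal alkyne carbon, the one that carries C3 of the chroman, to give an aryl/phenoxyl diradical that collapses to the quinone by transfer of the hydroxyl hydrogen to the aryl radical carbon. The closest known reaction type is the Moore rearrangement of 4-alkynyl-4-hydroxycyclobutenones derived from squarate esters, which is established for alkyl-substituted alkynes. The one ring that closes, quinone ring B, closes in the six-membered mode at C4′–C5′ with both alkyne carbons inside the ring (6-endo-dig), driven by release of the four-membered ring strain and by aromatisation in the diradical. No new stereocentre arises: C3 of the chroman is a spectator that is neither radical-bearing nor enolisable in the intermediates, and the carbinol centre of 23 is destroyed. The selectivity needed is six- over five-membered closure (quinone against 2-alkylidenecyclopentene-1,3-dione), which should be secured by the sp3, non-radical-stabilising substituent on the alkyne and by the free hydroxyl as internal hydrogen donor; the regiochemistry is fixed by connectivity, since the squarate core delivers C1′–C4′ with the two vicinal methoxy groups and the alkyne delivers C5′ (substituted) and C6′ (H).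

Step 13
Reactants: 24 5-[(S)-7,8-dimethoxy-6-(triisopropylsilyloxy)chroman-3-yl]-2,3-dimethoxy-1,4-benzoquinone
Product: 25 5-[(S)-6-hydroxy-7,8-dimethoxychroman-3-yl]-2,3-dimethoxy-1,4-benzoquinone
Conditions: HF·pyridine, pyridine, THF, 0 °C → rt
Reagents that add atoms: none
Why: Fluoride-mediated desilylation of the aryl TIPS ether under acidic rather than basic conditions should free the 6-OH while avoiding base-induced tautomerisation of the alkylquinone to a quinone methide, so C3 and the methoxyquinone stay intact.

**Compound list**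
1 | pent-4-ynoic acid | C#CCCC(=O)O | starting material
2 | (R)-4-benzyl-1,3-oxazolidin-2-one | O=C1N[C@H](Cc2ccccc2)CO1 | starting material
3 | pent-4-ynoic pivalic anhydride (not isolated) | C#CCCC(=O)OC(=O)C(C)(C)C | intermediate
4 | (R)-4-benzyl-3-(pent-4-ynoyl)-1,3-oxazolidin-2-one | C#CCCC(=O)N1[C@H](Cc2ccccc2)COC1=O | intermediate
5 | trimethyl orthoformate | COC(OC)OC | starting material
6 | trichlorotitanium (Z)-enolate of 4 (not isolated) | C#CC/C=C(\O[Ti](Cl)(Cl)Cl)N1[C@H](Cc2ccccc2)COC1=O | intermediate
7 | (R)-4-benzyl-3-[(S)-2-(dimethoxymethyl)pent-4-ynoyl]-1,3-oxazolidin-2-one | C#CC[C@@H](C(OC)OC)C(=O)N1[C@H](Cc2ccccc2)COC1=O | intermediate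
8 | (R)-2-(dimethoxymethyl)pent-4-yn-1-ol | C#CC[C@@H](C(OC)OC)CO | intermediate
9 | 4-methylbenzenesulfonyl chloride | Cc1ccc(cc1)S(Cl)(=O)=O | starting material
10 | (R)-2-(dimethoxymethyl)pent-4-yn-1-yl 4-methylbenzenesulfonate | C#CC[C@@H](C(OC)OC)COS(=O)(=O)c1ccc(C)cc1 | intermediate
11 | dimethyl squarate (3,4-dimethoxycyclobut-3-ene-1,2-dione) | COC1=C(OC)C(=O)C1=O | starting material
12 | lithium acetylide of 10 (not isolated) | [Li]C#CC[C@@H](C(OC)OC)COS(=O)(=O)c1ccc(C)cc1 | intermediate
13 | (R)-2-(dimethoxymethyl)-5-(1-hydroxy-2,3-dimethoxy-4-oxocyclobut-2-en-1-yl)pent-4-yn-1-yl 4-methylbenzenesulfonate (both carbinol epimers) | COC1=C(OC)C(O)(C#CC[C@@H](C(OC)OC)COS(=O)(=O)c2ccc(C)cc2)C1=O | intermediate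
14 | (R)-3-(4,5-dimethoxy-3,6-dioxocyclohexa-1,4-dien-1-yl)-2-(dimethoxymethyl)propyl 4-methylbenzenesulfonate | COC1=C(OC)C(=O)C(C[C@@H](C(OC)OC)COS(=O)(=O)c2ccc(C)cc2)=CC1=O | intermediate
15 | (R)-3-(2,5-dihydroxy-3,4-dimethoxyphenyl)-2-(dimethoxymethyl)propyl 4-methylbenzenesulfonate (not isolated) | COc1c(OC)c(O)c(C[C@@H](C(OC)OC)COS(=O)(=O)c2ccc(C)cc2)cc1O | intermediate
16 | (R)-3-(dimethoxymethyl)-7,8-dimethoxychroman-6-ol | COC(OC)[C@H]1COc2c(cc(O)c(OC)c2OC)C1 | intermediate
17 | chlorotriisopropylsilane | CC(C)[Si](Cl)(C(C)C)C(C)C | starting material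
18 | (R)-3-(dimethoxymethyl)-7,8-dimethoxy-6-(triisopropylsilyloxy)chroman | COC(OC)[C@H]1COc2c(cc(O[Si](C(C)C)(C(C)C)C(C)C)c(OC)c2OC)C1 | intermediate
19 | (R)-7,8-dimethoxy-6-(triisopropylsilyloxy)chroman-3-carbaldehyde | O=C[C@H]1COc2c(cc(O[Si](C(C)C)(C(C)C)C(C)C)c(OC)c2OC)C1 | intermediate
20 | dimethyl (1-diazo-2-oxopropyl)phosphonate (Ohira–Bestmann reagent) | COP(=O)(OC)C(=[N+]=[N-])C(C)=O | starting material
21 | (S)-3-ethynyl-7,8-dimethoxy-6-(triisopropylsilyloxy)chroman | C#C[C@H]1COc2c(cc(O[Si](C(C)C)(C(C)C)C(C)C)c(OC)c2OC)C1 | intermediate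
22 | lithium acetylide of 21 (not isolated) | [Li]C#C[C@H]1COc2c(cc(O[Si](C(C)C)(C(C)C)C(C)C)c(OC)c2OC)C1 | intermediate
23 | 4-{[(S)-7,8-dimethoxy-6-(triisopropylsilyloxy)chroman-3-yl]ethynyl}-4-hydroxy-2,3-dimethoxycyclobut-2-en-1-one (both carbinol epimers) | COC1=C(OC)C(O)(C#C[C@H]2COc3c(cc(O[Si](C(C)C)(C(C)C)C(C)C)c(OC)c3OC)C2)C1=O | intermediate
24 | 5-[(S)-7,8-dimethoxy-6-(triisopropylsilyloxy)chroman-3-yl]-2,3-dimethoxy-1,4-benzoquinone | COC1=C(OC)C(=O)C([C@H]2COc3c(cc(O[Si](C(C)C)(C(C)C)C(C)C)c(OC)c3OC)C2)=CC1=O | intermediate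
25 | 5-[(S)-6-hydroxy-7,8-dimethoxychroman-3-yl]-2,3-dimethoxy-1,4-benzoquinone | COC1=C(OC)C(=O)C([C@H]2COc3c(cc(O)c(OC)c3OC)C2)=CC1=O | target

**Step count and risks**
Total step count: 13. Longest linear sequence: 13 steps (from 1).

Three steps most likely to fail:

1. Step 12. What may go wrong: closure of the enynylketene in the five-membered mode, or diversion of the diradical by hydrogen abstraction before the hydroxyl hydrogen is transferred. The fallback moves the ring expansion into the closed-shell electrocyclic manifold and sets out from 23. Semi-hydrogenation (H2, Pd/CaCO3 poisoned with Pb(OAc)2, quinoline, EtOAc, rt) should give 4-hydroxy-2,3-dimethoxy-4-{(Z)-2-[(S)-7,8-dimethoxy-6-(triisopropylsilyloxy)chroman-3-yl]vinyl}cyclobut-2-en-1-one F1. Thermolysis of this 4-alkenyl-4-hydroxycyclobutenone (toluene, 110 °C, or p-xylene, 138 °C, if the inside substituent slows closure) opens it to a dienylketene that closes by 6π-electrocyclisation and tautomerises to 5-[(S)-7,8-dimethoxy-6-(triisopropylsilyloxy)chroman-3-yl]-2,3-dimethoxybenzene-1,4-diol F2, with no diradical and no five-membered alternative. Oxidation with Ag2O (Et2O, rt) should then give quinone 24, where the route is rejoined.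

2. Step 10. What may go wrong: loss of configuration at C3 by enolisation of aldehyde 19 (or β-elimination and re-addition of the aryloxide) in basic methanol. The fallback is a Corey–Fuchs sequence that avoids methanolic base and sets out from 19. CBr4, PPh3 and Et3N (CH2Cl2, 0 °C) should give (S)-3-(2,2-dibromovinyl)-7,8-dimethoxy-6-(triisopropylsilyloxy)chroman F3. n-BuLi (2.1 equiv, THF, −78 °C) should convert it by bromine–lithium exchange and 1,2-shift directly into lithium acetylide 22, where the route is rejoined; 22 is treated in the same flask with 11 as in step 11.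

3. Step 13. What may go wrong: erosion of C3 through tautomerisation of the alkylquinone to a quinone methide, or degradation of the methoxyquinone by fluoride during desilylation. The fallback reverses the order of the last two operations and sets out from 23. Buffered desilylation before any quinone is present (TBAF, AcOH, THF, 0 °C) should give 4-hydroxy-4-{[(S)-6-hydroxy-7,8-dimethoxychroman-3-yl]ethynyl}-2,3-dimethoxycyclobut-2-en-1-one F4. Thermolysis of this free phenol (p-xylene, degassed, 138 °C) by the same ring expansion as in step 12 should then give 25 directly, where the route is rejoined.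

**Further compounds**
F1 | step 12 | 4-hydroxy-2,3-dimethoxy-4-{(Z)-2-[(S)-7,8-dimethoxy-6-(triisopropylsilyloxy)chroman-3-yl]vinyl}cyclobut-2-en-1-one | COC1=C(OC)C(O)(/C=C\[C@H]2COc3c(cc(O[Si](C(C)C)(C(C)C)C(C)C)c(OC)c3OC)C2)C1=O
F2 | step 12 | 5-[(S)-7,8-dimethoxy-6-(triisopropylsilyloxy)chroman-3-yl]-2,3-dimethoxybenzene-1,4-diol | COc1c(OC)c(O)c([C@H]2COc3c(cc(O[Si](C(C)C)(C(C)C)C(C)C)c(OC)c3OC)C2)cc1O
F3 | step 10 | (S)-3-(2,2-dibromovinyl)-7,8-dimethoxy-6-(triisopropylsilyloxy)chroman | BrC(Br)=C[C@H]1COc2c(cc(O[Si](C(C)C)(C(C)C)C(C)C)c(OC)c2OC)C1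
F4 | step 13 | 4-hydroxy-4-{[(S)-6-hydroxy-7,8-dimethoxychroman-3-yl]ethynyl}-2,3-dimethoxycyclobut-2-en-1-one | COC1=C(OC)C(O)(C#C[C@H]2COc3c(cc(O)c(OC)c3OC)C2)C1=O
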